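**Plan**

1. Disconnections: (a) the eight phenolic MOM ethers; (b) the pyran-2,4-dione ring at O1–C8a and C4–C4a, leaving a ring A aryne and a 2-aryl-2-prenylmalonic acid half-ester; (c) the cyclohexene at C1–C6 and C4–C5 (cyclohexenyl locants: C1 on ring A, C5 aryl, C6 aroyl), leaving an (E)-2′-hydroxychalcone and a ring A 1-aryl-3-methylbutadiene.
2. Enabling feature: in the chromane-2,4-dione, O1–C8a and C4–C4a lie on neighbouring ring A carbons and the C5 oxygen flanks C4a. This is the pattern of a 3-alkoxyaryne, which takes an oxygen nucleophile at C8a and leaves the aryl anion at C4a, beside the alkoxy group and within reach of the second malonate carbonyl.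
3. Forward order: half-ester (steps 1–4), chalcone (5–7) and diene (8–13) are made separately. The cyclohexene ring forms first (14), ring A is armed as the ortho-silyl triflate (15–17), the pyran-2,4-dione ring closes in step 18, and deprotection ends the route.
4. Stereochemistry: C3 comes from esterase desymmetrisation of the prochiral malonate. Cyclohexene C1 and C5 come from a boron–VANOL-catalysed endo Diels–Alder reaction. The target has the aroyl group trans to ring A but cis to the 5-aryl group, which an (E)-chalcone cannot give directly, so C6 is inverted by base equilibration of the endo adduct (step 16).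

Key step: step 18

Assumption: the (S)-VANOL–boron catalyst is taken to give the (1R,5R,6S) endo adduct and pig liver esterase the (2R) half-ester; should either sense be opposite, (R)-VANOL or an enantiocomplementary esterase isoenzyme takes its place.

**Route**

Step 1
Reactants: 1 4-bromobenzene-1,3-diol (4-bromoresorcinol)
Product: 2 1-bromo-2,4-bis(methoxymethoxy)benzene
Conditions: MOMCl, i-Pr2NEt, CH2Cl2, 0 °C → rt
Reagents that add atoms: chloromethyl methyl ether, COCCl
Why: Both phenols are O-alkylated by the chloromethyl ether under amine base (Williamson-type acetal formation), a routine protection of resorcinols.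

Step 2
Reactants: 2 1-bromo-2,4-bis(methoxymethoxy)benzene; 3 dimethyl malonate
Product: 4 dimethyl 2-[2,4-bis(methoxymethoxy)phenyl]propanedioate
Conditions: Pd(dba)2 (2 mol %), P(t-Bu)3 (4 mol %), K3PO4, toluene, 80 °C
Reagents that add atoms: none
Why: Palladium-catalysed α-arylation of a malonate with an electron-rich aryl bromide works with a bulky trialkylphosphine and phosphate base, and the hindered monoarylated malonate should not react again.

Step 3
Reactants: 4 dimethyl 2-[2,4-bis(methoxymethoxy)phenyl]propanedioate; 5 1-bromo-3-methylbut-2-ene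
Product: 6 dimethyl 2-[2,4-bis(methoxymethoxy)phenyl]-2-(3-methylbut-2-en-1-yl)propanedioate
Conditions: NaH, THF/DMF, 0 °C; then 5, rt
Reagents that add atoms: none
Why: The stabilised malonate anion is C-alkylated at the primary carbon of the allylic bromide (SN2 alkylation), which creates the prochiral quaternary carbon.

Step 4
Reactants: 6 dimethyl 2-[2,4-bis(methoxymethoxy)phenyl]-2-(3-methylbut-2-en-1-yl)propanedioate
Product: 7 (2R)-2-[2,4-bis(methoxymethoxy)phenyl]-2-(methoxycarbonyl)-5-methylhex-4-enoic acid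
Conditions: pig liver esterase, 0.1 M phosphate buffer pH 7.5, 10 % DMSO, 30 °C, pH-stat (1 M NaOH); then citric acid to pH 4
Reagents that add atoms: water, O
Why: Enzymatic desymmetrisation of a prochiral disubstituted malonate hydrolyses one enantiotopic ester only, so the quaternary centre (2R) is set by the enzyme's discrimination between the aryl and prenyl groups, and the half-ester carboxylate should not be hydrolysed further.

Step 5
Reactants: 8 1-(2,4-dihydroxyphenyl)ethan-1-one
Product: 9 1-[2-hydroxy-4-(methoxymethoxy)phenyl]ethan-1-one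
Conditions: MOMCl (1.1 equiv), K2CO3, acetone, rt
Reagents that add atoms: chloromethyl methyl ether, COCCl
Why: Only the 4-hydroxyl is alkylated (regioselective Williamson etherification) because the 2-hydroxyl is held in a hydrogen bond to the ketone.

Step 6
Reactants: 10 2,4-dihydroxybenzaldehyde
Product: 11 2,4-bis(methoxymethoxy)benzaldehyde
Conditions: MOMCl, i-Pr2NEt, CH2Cl2, 0 °C → rt
Reagents that add atoms: chloromethyl methyl ether, COCCl
Why: Both phenols of the aldehyde are capped by O-alkylation with the chloromethyl ether, a standard protection.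

Step 7
Reactants: 9 1-[2-hydroxy-4-(methoxymethoxy)phenyl]ethan-1-one; 11 2,4-bis(methoxymethoxy)benzaldehyde
Product: 12 (2E)-3-[2,4-bis(methoxymethoxy)phenyl]-1-[2-hydroxy-4-(methoxymethoxy)phenyl]prop-2-en-1-one
Conditions: KOH, EtOH/H2O, rt
Reagents that add atoms: none
Why: Claisen–Schmidt aldol condensation of the acetophenone enolate with the non-enolisable aldehyde gives the (E)-enone after dehydration, with MOM ethers stable to base.

Step 8
Reactants: 13 2,4,6-trihydroxybenzaldehyde
Product: 14 4-[(tert-butyldimethylsilyl)oxy]-2,6-dihydroxybenzaldehyde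
Conditions: TBSCl (1.05 equiv), imidazole, DMF, 0 °C
Reagents that add atoms: tert-butyldimethylsilyl chloride, CC(C)(C)[Si](C)(C)Cl
Why: O-silylation should go to the 4-hydroxyl, the most acidic one and the only one that neither flanks nor hydrogen-bonds to the aldehyde.

Step 9
Reactants: 14 4-[(tert-butyldimethylsilyl)oxy]-2,6-dihydroxybenzaldehyde
Product: 15 4-[(tert-butyldimethylsilyl)oxy]-2,6-bis(methoxymethoxy)benzaldehyde
Conditions: MOMCl, i-Pr2NEt, CH2Cl2, 0 → 40 °C
Reagents that add atoms: chloromethyl methyl ether, COCCl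
Why: The two remaining hydroxyls are O-alkylated as MOM ethers, which leaves the silyl ether as the single differentiated oxygen of ring A.

Step 10
Reactants: 15 4-[(tert-butyldimethylsilyl)oxy]-2,6-bis(methoxymethoxy)benzaldehyde
Product: 16 3-bromo-4-[(tert-butyldimethylsilyl)oxy]-2,6-bis(methoxymethoxy)benzaldehyde
Conditions: NBS (1.0 equiv), MeCN, 0 °C
Reagents that add atoms: N-bromosuccinimide, O=C1CCC(=O)N1Br
Why: Electrophilic aromatic bromination can only occur at the two equivalent free positions, each ortho or para to three oxygen substituents and meta to the aldehyde.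

Step 11
Reactants: 16 3-bromo-4-[(tert-butyldimethylsilyl)oxy]-2,6-bis(methoxymethoxy)benzaldehyde; 17 diethyl (2-methylprop-2-en-1-yl)phosphonate
Product: 18 {2-bromo-3,5-bis(methoxymethoxy)-4-[(1E)-3-methylbuta-1,3-dien-1-yl]phenoxy}(tert-butyl)dimethylsilane
Conditions: 17, KN(SiMe3)2, THF, −78 °C; then 16, −78 °C → rt
Reagents that add atoms: none
Why: Horner–Wadsworth–Emmons olefination with the allylic phosphonate anion gives the 1-aryl-3-methylbuta-1,3-diene, the (E)-alkene being favoured in the phosphate elimination.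

Step 12
Reactants: 18 {2-bromo-3,5-bis(methoxymethoxy)-4-[(1E)-3-methylbuta-1,3-dien-1-yl]phenoxy}(tert-butyl)dimethylsilane
Product: 19 2-bromo-3,5-bis(methoxymethoxy)-4-[(1E)-3-methylbuta-1,3-dien-1-yl]phenol
Conditions: Bu4NF, THF, 0 °C; pH 7 buffer
Reagents that add atoms: none
Why: Fluoride cleaves the aryl silyl ether (desilylation) without touching the MOM ethers, the aryl bromide or the diene.

Step 13
Reactants: 19 2-bromo-3,5-bis(methoxymethoxy)-4-[(1E)-3-methylbuta-1,3-dien-1-yl]phenol
Product: 23 3,5-bis(methoxymethoxy)-4-[(1E)-3-methylbuta-1,3-dien-1-yl]-2-(trimethylsilyl)phenyl 2,2-dimethylpropanoate, via aryl trimethylsilyl ether 20 (not isolated), via aryllithium 21 (not isolated), via lithium silylphenolate 22 (not isolated)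
Conditions: (Me3Si)2NH, THF, 65 °C, then evaporate; n-BuLi (1.05 equiv), THF, −100 → −78 °C; t-BuCOCl, −78 → 0 °C
Reagents that add atoms: hexamethyldisilazane, C[Si](C)(C)N[Si](C)(C)C; pivaloyl chloride, CC(C)(C)C(Cl)=O
Why: O-silylation, bromine–lithium exchange (far faster than carbolithiation of the diene at −100 °C) and retro-Brook 1,3 O→C silyl migration put the silyl group ortho to oxygen, and the phenolate is acylated in the same flask to a base-labile ester.

Step 14
Reactants: 12 (2E)-3-[2,4-bis(methoxymethoxy)phenyl]-1-[2-hydroxy-4-(methoxymethoxy)phenyl]prop-2-en-1-one; 23 3,5-bis(methoxymethoxy)-4-[(1E)-3-methylbuta-1,3-dien-1-yl]-2-(trimethylsilyl)phenyl 2,2-dimethylpropanoate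
Product: 24 4-{(1R,5R,6S)-5-[2,4-bis(methoxymethoxy)phenyl]-6-[2-hydroxy-4-(methoxymethoxy)benzoyl]-3-methylcyclohex-2-en-1-yl}-3,5-bis(methoxymethoxy)-2-(trimethylsilyl)phenyl 2,2-dimethylpropanoate
Conditions: (S)-VANOL (20 mol %), BH3·THF (20 mol %), AcOH (20 mol %), THF, rt, then evaporate; 12, 23 (1.5 equiv), PhCF3, 4 Å molecular sieves, 25 °C
Reagents that add atoms: none
Why: In this boron–biaryldiol-catalysed Diels–Alder reaction of a 2′-hydroxychalcone the chelated boron activates the enone and its ligand shields one face; the endo mode places ring A cis to the aroyl group, the (E)-enone places aroyl trans to the 5-aryl group, the ligand fixes the absolute configuration at C1 and C5, and the exo isomer is removed by chromatography.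

Step 15
Reactants: 24 4-{(1R,5R,6S)-5-[2,4-bis(methoxymethoxy)phenyl]-6-[2-hydroxy-4-(methoxymethoxy)benzoyl]-3-methylcyclohex-2-en-1-yl}-3,5-bis(methoxymethoxy)-2-(trimethylsilyl)phenyl 2,2-dimethylpropanoate
Product: 25 4-{(1R,5R,6S)-6-[2,4-bis(methoxymethoxy)benzoyl]-5-[2,4-bis(methoxymethoxy)phenyl]-3-methylcyclohex-2-en-1-yl}-3,5-bis(methoxymethoxy)-2-(trimethylsilyl)phenyl 2,2-dimethylpropanoate
Conditions: NaH (1.1 equiv), MOMCl, DMF, 0 °C
Reagents that add atoms: chloromethyl methyl ether, COCCl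
Why: The chelated phenol is deprotonated and alkylated (Williamson etherification), so that the ketone can enolise in the next step and no second phenol competes in the later triflation.

Step 16
Reactants: 25 4-{(1R,5R,6S)-6-[2,4-bis(methoxymethoxy)benzoyl]-5-[2,4-bis(methoxymethoxy)phenyl]-3-methylcyclohex-2-en-1-yl}-3,5-bis(methoxymethoxy)-2-(trimethylsilyl)phenyl 2,2-dimethylpropanoate
Product: 27 4-{(1R,5R,6R)-6-[2,4-bis(methoxymethoxy)benzoyl]-5-[2,4-bis(methoxymethoxy)phenyl]-3-methylcyclohex-2-en-1-yl}-3,5-bis(methoxymethoxy)-2-(trimethylsilyl)phenol, via 6S sodium phenolate 26 (not isolated)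
Conditions: NaOMe, MeOH/THF, 50 °C; pH 7 buffer
Reagents that add atoms: none
Why: Methoxide removes the pivalate (transesterification) and reversibly enolises the ketone (base-mediated epimerisation); equilibration should move the aroyl group away from its larger neighbour, the doubly ortho-substituted ring A aryl, giving the 6R epimer (aroyl trans to ring A, cis to the 5-aryl group) in analogy to the cis-to-trans epimerisation of endo adducts of 1-aryl dienes, while C1 and C5 are not acidic and stay.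

Step 17
Reactants: 27 4-{(1R,5R,6R)-6-[2,4-bis(methoxymethoxy)benzoyl]-5-[2,4-bis(methoxymethoxy)phenyl]-3-methylcyclohex-2-en-1-yl}-3,5-bis(methoxymethoxy)-2-(trimethylsilyl)phenol
Product: 28 4-{(1R,5R,6R)-6-[2,4-bis(methoxymethoxy)benzoyl]-5-[2,4-bis(methoxymethoxy)phenyl]-3-methylcyclohex-2-en-1-yl}-3,5-bis(methoxymethoxy)-2-(trimethylsilyl)phenyl trifluoromethanesulfonate
Conditions: Tf2O, pyridine, CH2Cl2, −40 → 0 °C
Reagents that add atoms: trifluoromethanesulfonic anhydride, O=S(=O)(OS(=O)(=O)C(F)(F)F)C(F)(F)F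
Why: O-sulfonylation of the phenol gives the ortho-silyl aryl triflate, and at low temperature with pyridine the MOM ethers, the aryl silane and the hindered ketone should be left alone.

Step 18
Reactants: 28 4-{(1R,5R,6R)-6-[2,4-bis(methoxymethoxy)benzoyl]-5-[2,4-bis(methoxymethoxy)phenyl]-3-methylcyclohex-2-en-1-yl}-3,5-bis(methoxymethoxy)-2-(trimethylsilyl)phenyl trifluoromethanesulfonate; 7 (2R)-2-[2,4-bis(methoxymethoxy)phenyl]-2-(methoxycarbonyl)-5-methylhex-4-enoic acid
Product: 31 (3S)-3-[2,4-bis(methoxymethoxy)phenyl]-6-{(1R,5R,6R)-6-[2,4-bis(methoxymethoxy)benzoyl]-5-[2,4-bis(methoxymethoxy)phenyl]-3-methylcyclohex-2-en-1-yl}-5,7-bis(methoxymethoxy)-3-(3-methylbut-2-en-1-yl)chromane-2,4-dione, via trimethylsilyl ester 29 (not isolated), via aryne 30 (not isolated)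
Conditions: 7 (1.4 equiv), (Me3Si)2NH, THF, 60 °C, then evaporate; 28 (1 equiv), CsF (1.2 equiv), 18-crown-6, THF, 23 → 50 °C
Reagents that add atoms: none
Why: Proposed new method: fluoride frees a dry cesium carboxylate from silyl ester 29 and desilylates 28 with loss of triflate to the 3-alkoxyaryne 30; the carboxylate oxygen adds at C8a and the aryl anion left at C4a attacks the methyl ester through a six-membered transition state and expels methoxide. The closest known reaction type is the fluoride-induced annulation of arynes with ortho-hydroxy- or ortho-aminobenzoates, in which the heteroatom adds to the aryne and the aryl anion acylates the ester. The pyran-2,4-dione ring closes by 6-exo-trig acyl substitution at C4–C4a after the intermolecular O1–C8a bond is made. No stereocentre is formed: C3 is quaternary and cannot enolise, and cyclohexene C6 already has its equilibrium configuration from step 16. The step needs oxygen attack at C8a and not C4a, which the inductive pull of the C5 oxygen on the distorted aryne secures, and it needs acylation to outrun protonation of the aryl anion, for which the medium is kept aprotic (silyl ester in place of the free acid, THF). The methoxide set free is consumed at silicon by the excess silyl ester or by remaining 28, so it should not open the aryl lactone.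

Step 19
Reactants: 31 (3S)-3-[2,4-bis(methoxymethoxy)phenyl]-6-{(1R,5R,6R)-6-[2,4-bis(methoxymethoxy)benzoyl]-5-[2,4-bis(methoxymethoxy)phenyl]-3-methylcyclohex-2-en-1-yl}-5,7-bis(methoxymethoxy)-3-(3-methylbut-2-en-1-yl)chromane-2,4-dione
Product: 32 (3S)-6-[(1R,5R,6R)-6-(2,4-dihydroxybenzoyl)-5-(2,4-dihydroxyphenyl)-3-methylcyclohex-2-en-1-yl]-3-(2,4-dihydroxyphenyl)-5,7-dihydroxy-3-(3-methylbut-2-en-1-yl)chromane-2,4-dione
Conditions: Me3SiOTf (24 equiv), 2,2′-bipyridyl (36 equiv), MeCN, 0 °C → rt; then H2O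
Reagents that add atoms: none
Why: Silyl triflate buffered by bipyridyl converts aryl MOM ethers into silyl ethers that hydrolyse on work-up (non-protic acetal cleavage), which should spare the prenyl group, the aryl lactone and the stereocentre next to the ketone.

**Compound list**

1 | 4-bromobenzene-1,3-diol | Oc1ccc(Br)c(O)c1 | starting material
2 | 1-bromo-2,4-bis(methoxymethoxy)benzene | COCOc1ccc(Br)c(OCOC)c1 | intermediate
3 | dimethyl malonate | COC(=O)CC(=O)OC | starting material
4 | dimethyl 2-[2,4-bis(methoxymethoxy)phenyl]propanedioate | COCOc1ccc(C(C(=O)OC)C(=O)OC)c(OCOC)c1 | intermediate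
5 | 1-bromo-3-methylbut-2-ene | CC(C)=CCBr | starting material
6 | dimethyl 2-[2,4-bis(methoxymethoxy)phenyl]-2-(3-methylbut-2-en-1-yl)propanedioate | COCOc1ccc(C(CC=C(C)C)(C(=O)OC)C(=O)OC)c(OCOC)c1 | intermediate
7 | (2R)-2-[2,4-bis(methoxymethoxy)phenyl]-2-(methoxycarbonyl)-5-methylhex-4-enoic acid | CC(C)=CC[C@@](C(=O)OC)(c1ccc(OCOC)cc1OCOC)C(=O)O | intermediate
8 | 1-(2,4-dihydroxyphenyl)ethan-1-one | CC(=O)c1ccc(O)cc1O | starting material
9 | 1-[2-hydroxy-4-(methoxymethoxy)phenyl]ethan-1-one | CC(=O)c1ccc(OCOC)cc1O | intermediate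
10 | 2,4-dihydroxybenzaldehyde | O=Cc1ccc(O)cc1O | starting material
11 | 2,4-bis(methoxymethoxy)benzaldehyde | COCOc1ccc(C=O)c(OCOC)c1 | intermediate
12 | (2E)-3-[2,4-bis(methoxymethoxy)phenyl]-1-[2-hydroxy-4-(methoxymethoxy)phenyl]prop-2-en-1-one | COCOc1ccc(/C=C/C(=O)c2ccc(OCOC)cc2O)c(OCOC)c1 | intermediate
13 | 2,4,6-trihydroxybenzaldehyde | O=Cc1c(O)cc(O)cc1O | starting material
14 | 4-[(tert-butyldimethylsilyl)oxy]-2,6-dihydroxybenzaldehyde | CC(C)(C)[Si](C)(C)Oc1cc(O)c(C=O)c(O)c1 | intermediate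
15 | 4-[(tert-butyldimethylsilyl)oxy]-2,6-bis(methoxymethoxy)benzaldehyde | CC(C)(C)[Si](C)(C)Oc1cc(OCOC)c(C=O)c(OCOC)c1 | intermediate
16 | 3-bromo-4-[(tert-butyldimethylsilyl)oxy]-2,6-bis(methoxymethoxy)benzaldehyde | CC(C)(C)[Si](C)(C)Oc1cc(OCOC)c(C=O)c(OCOC)c1Br | intermediate
17 | diethyl (2-methylprop-2-en-1-yl)phosphonate | C=C(C)CP(=O)(OCC)OCC | starting material
18 | {2-bromo-3,5-bis(methoxymethoxy)-4-[(1E)-3-methylbuta-1,3-dien-1-yl]phenoxy}(tert-butyl)dimethylsilane | C=C(C)/C=C/c1c(OCOC)cc(O[Si](C)(C)C(C)(C)C)c(Br)c1OCOC | intermediate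
19 | 2-bromo-3,5-bis(methoxymethoxy)-4-[(1E)-3-methylbuta-1,3-dien-1-yl]phenol | C=C(C)/C=C/c1c(OCOC)cc(O)c(Br)c1OCOC | intermediate
20 | {2-bromo-3,5-bis(methoxymethoxy)-4-[(1E)-3-methylbuta-1,3-dien-1-yl]phenoxy}trimethylsilane (formed in the flask) | C=C(C)/C=C/c1c(OCOC)cc(O[Si](C)(C)C)c(Br)c1OCOC | intermediate
21 | {2,4-bis(methoxymethoxy)-3-[(1E)-3-methylbuta-1,3-dien-1-yl]-6-[(trimethylsilyl)oxy]phenyl}lithium (formed in the flask) | [Li]c1c(O[Si](C)(C)C)cc(OCOC)c(/C=C/C(C)=C)c1OCOC | intermediate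
22 | lithium 3,5-bis(methoxymethoxy)-4-[(1E)-3-methylbuta-1,3-dien-1-yl]-2-(trimethylsilyl)phenolate (formed in the flask) | [Li+].[O-]c1cc(OCOC)c(/C=C/C(C)=C)c(OCOC)c1[Si](C)(C)C | intermediate
23 | 3,5-bis(methoxymethoxy)-4-[(1E)-3-methylbuta-1,3-dien-1-yl]-2-(trimethylsilyl)phenyl 2,2-dimethylpropanoate | C=C(C)/C=C/c1c(OCOC)cc(OC(=O)C(C)(C)C)c([Si](C)(C)C)c1OCOC | intermediate
24 | 4-{(1R,5R,6S)-5-[2,4-bis(methoxymethoxy)phenyl]-6-[2-hydroxy-4-(methoxymethoxy)benzoyl]-3-methylcyclohex-2-en-1-yl}-3,5-bis(methoxymethoxy)-2-(trimethylsilyl)phenyl 2,2-dimethylpropanoate (endo adduct) | CC(C)(C)C(=O)Oc1cc(OCOC)c([C@@H]2C=C(C)C[C@@H](c3ccc(OCOC)cc3OCOC)[C@@H]2C(=O)c2ccc(OCOC)cc2O)c(OCOC)c1[Si](C)(C)C | intermediate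
25 | 4-{(1R,5R,6S)-6-[2,4-bis(methoxymethoxy)benzoyl]-5-[2,4-bis(methoxymethoxy)phenyl]-3-methylcyclohex-2-en-1-yl}-3,5-bis(methoxymethoxy)-2-(trimethylsilyl)phenyl 2,2-dimethylpropanoate | CC(C)(C)C(=O)Oc1cc(OCOC)c([C@@H]2C=C(C)C[C@@H](c3ccc(OCOC)cc3OCOC)[C@@H]2C(=O)c2ccc(OCOC)cc2OCOC)c(OCOC)c1[Si](C)(C)C | intermediate
26 | sodium 4-{(1R,5R,6S)-6-[2,4-bis(methoxymethoxy)benzoyl]-5-[2,4-bis(methoxymethoxy)phenyl]-3-methylcyclohex-2-en-1-yl}-3,5-bis(methoxymethoxy)-2-(trimethylsilyl)phenolate (formed in the flask) | [Na+].[O-]c1cc(OCOC)c([C@@H]2C=C(C)C[C@@H](c3ccc(OCOC)cc3OCOC)[C@@H]2C(=O)c2ccc(OCOC)cc2OCOC)c(OCOC)c1[Si](C)(C)C | intermediate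
27 | 4-{(1R,5R,6R)-6-[2,4-bis(methoxymethoxy)benzoyl]-5-[2,4-bis(methoxymethoxy)phenyl]-3-methylcyclohex-2-en-1-yl}-3,5-bis(methoxymethoxy)-2-(trimethylsilyl)phenol | Oc1cc(OCOC)c([C@@H]2C=C(C)C[C@@H](c3ccc(OCOC)cc3OCOC)[C@H]2C(=O)c2ccc(OCOC)cc2OCOC)c(OCOC)c1[Si](C)(C)C | intermediate
28 | 4-{(1R,5R,6R)-6-[2,4-bis(methoxymethoxy)benzoyl]-5-[2,4-bis(methoxymethoxy)phenyl]-3-methylcyclohex-2-en-1-yl}-3,5-bis(methoxymethoxy)-2-(trimethylsilyl)phenyl trifluoromethanesulfonate | C[Si](C)(C)c1c(OS(=O)(=O)C(F)(F)F)cc(OCOC)c([C@@H]2C=C(C)C[C@@H](c3ccc(OCOC)cc3OCOC)[C@H]2C(=O)c2ccc(OCOC)cc2OCOC)c1OCOC | intermediate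
29 | trimethylsilyl (2S)-2-[2,4-bis(methoxymethoxy)phenyl]-2-(methoxycarbonyl)-5-methylhex-4-enoate (formed in the flask; same spatial arrangement as 7) | CC(C)=CC[C@@](C(=O)OC)(c1ccc(OCOC)cc1OCOC)C(=O)O[Si](C)(C)C | intermediate
30 | 4-{(1R,5R,6R)-6-[2,4-bis(methoxymethoxy)benzoyl]-5-[2,4-bis(methoxymethoxy)phenyl]-3-methylcyclohex-2-en-1-yl}-3,5-bis(methoxymethoxy)-1,2-didehydrobenzene (aryne, formed in the flask) | COCOC1=C([C@@H]2C=C(C)C[C@@H](c3ccc(OCOC)cc3OCOC)[C@H]2C(=O)c2ccc(OCOC)cc2OCOC)C(OCOC)=CC#C1 | intermediate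
31 | (3S)-3-[2,4-bis(methoxymethoxy)phenyl]-6-{(1R,5R,6R)-6-[2,4-bis(methoxymethoxy)benzoyl]-5-[2,4-bis(methoxymethoxy)phenyl]-3-methylcyclohex-2-en-1-yl}-5,7-bis(methoxymethoxy)-3-(3-methylbut-2-en-1-yl)chromane-2,4-dione | CC(C)=CC[C@@]1(c2ccc(OCOC)cc2OCOC)C(=O)Oc2cc(OCOC)c([C@@H]3C=C(C)C[C@@H](c4ccc(OCOC)cc4OCOC)[C@H]3C(=O)c3ccc(OCOC)cc3OCOC)c(OCOC)c2C1=O | intermediate
32 | (3S)-6-[(1R,5R,6R)-6-(2,4-dihydroxybenzoyl)-5-(2,4-dihydroxyphenyl)-3-methylcyclohex-2-en-1-yl]-3-(2,4-dihydroxyphenyl)-5,7-dihydroxy-3-(3-methylbut-2-en-1-yl)chromane-2,4-dione | CC(C)=CC[C@@]1(c2ccc(O)cc2O)C(=O)Oc2cc(O)c([C@@H]3C=C(C)C[C@@H](c4ccc(O)cc4O)[C@H]3C(=O)c3ccc(O)cc3O)c(O)c2C1=O | target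

**Step count and risks**

Total: 19 steps. Longest linear sequence: 12 steps (13 → 32, steps 8–19).

Steps most likely to fail:

1. Step 18 (the new annulation). The aryl anion may be protonated or silylated before it reaches the ester, or it may shift the acyl group from oxygen to carbon through attack on the near carbonyl, or the methoxide may open the lactone once silicon is used up. The fallback uses known reactions only, sets out from 27 and returns at 31. N-Iodosuccinimide in MeCN at −20 °C should replace the silyl group by iodine (ipso-iododesilylation, faster on the phenol ring than any reaction at the alkenes) to give the iodophenol F1. Steglich esterification of F1 with acid 7 (carbodiimide, DMAP) gives the iodoaryl methyl malonate F2. Iodine–magnesium exchange with i-PrMgCl·LiCl in THF at −40 °C and Parham-type cyclisation of the arylmagnesium onto the methyl ester then close the same C4–C4a bond and give 31.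

2. Step 16 (equilibration at C6). The equilibrium may stop at a mixture or rest on the 6S side, because the gain from moving the aroyl group away from ring A is paid for by a new cis relation to the 5-aryl group.

3. Step 4 (enzymatic desymmetrisation). Hydrolysis of this bulky, poorly soluble diester may be slow, poorly selective or of the wrong sense. The fallback is a classical resolution, sets out from 6 and returns at 7. One equivalent of KOH in MeOH/H2O gives the racemic half-ester F3. Crystallisation with 1-phenylethylamine (enantiomer chosen so that the 2R acid separates) gives the less soluble diastereomeric salt F4, and acidification with citric acid releases 7.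

**Further compounds**

F1 | step 18 | 4-{(1R,5R,6R)-6-[2,4-bis(methoxymethoxy)benzoyl]-5-[2,4-bis(methoxymethoxy)phenyl]-3-methylcyclohex-2-en-1-yl}-2-iodo-3,5-bis(methoxymethoxy)phenol | Oc1cc(OCOC)c([C@@H]2C=C(C)C[C@@H](c3ccc(OCOC)cc3OCOC)[C@H]2C(=O)c2ccc(OCOC)cc2OCOC)c(OCOC)c1I
F2 | step 18 | 1-(4-{(1R,5R,6R)-6-[2,4-bis(methoxymethoxy)benzoyl]-5-[2,4-bis(methoxymethoxy)phenyl]-3-methylcyclohex-2-en-1-yl}-2-iodo-3,5-bis(methoxymethoxy)phenyl) 3-methyl (2S)-2-[2,4-bis(methoxymethoxy)phenyl]-2-(3-methylbut-2-en-1-yl)propanedioate | CC(C)=CC[C@@](C(=O)OC)(c1ccc(OCOC)cc1OCOC)C(=O)Oc1cc(OCOC)c([C@@H]2C=C(C)C[C@@H](c3ccc(OCOC)cc3OCOC)[C@H]2C(=O)c2ccc(OCOC)cc2OCOC)c(OCOC)c1I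
F3 | step 4 | racemic 2-[2,4-bis(methoxymethoxy)phenyl]-2-(methoxycarbonyl)-5-methylhex-4-enoic acid | CC(C)=CCC(C(=O)OC)(c1ccc(OCOC)cc1OCOC)C(=O)O
F4 | step 4 | 1-phenylethan-1-aminium (2R)-2-[2,4-bis(methoxymethoxy)phenyl]-2-(methoxycarbonyl)-5-methylhex-4-enoate (hand of the amine not drawn) | CC(C)=CC[C@@](C(=O)OC)(c1ccc(OCOC)cc1OCOC)C(=O)[O-].CC([NH3+])c1ccccc1
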